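The oxocane hides a local C2 axis through ring carbon C8: C7 and C9 (CHCl, both S) and C6 and C10 (CH–O, both S) are symmetry-related. The route builds this C6–C10 tetrad in one two-directional operation: propane-1,3-diol, which becomes C7–C8–C9, is coupled at both carbinol carbons with an acrolein-derived acyloxyallyl donor under iridium-catalysed transfer hydrogenation, which forms C6–C7 and C9–C10 and all four stereocentres under catalyst control. Double inversion then installs both chlorides, ester methylenation and enol ether–olefin metathesis close the ring and tell the two vinyl arms apart, and a hydroxyl-directed hydrogenation sets C12.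

Key step: step 2

Remark on numbering: atoms are numbered along the C15 chain, C1 (alkyne CH) to C15 (CH3); the ring oxygen bridges C6 and C12.
Assumption: (S)-SEGPHOS is taken to give the (3S,4R) sense at each new C–C bond, by analogy with the related anti-crotylation; if the sense proves opposite, (R)-SEGPHOS is used.
Assumption: compounds 10 and 21 are purchased.

Step 1
Reactants: 1 acrolein; 2 benzoic anhydride
Product: 3 prop-2-ene-1,1-diyl dibenzoate
Conditions: FeCl3 (2 mol%), CH2Cl2, 0 °C to rt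
Reagents that add atoms: none
Why: Lewis-acid-catalysed acylal formation (1,1-diacyloxylation of an aldehyde by an anhydride) should give the gem-dibenzoate; no stereocentre is formed.

Step 2
Reactants: 4 propane-1,3-diol; 3 prop-2-ene-1,1-diyl dibenzoate (3 equiv)
Product: 6 (3S,4R,6R,7S)-4,6-dihydroxynona-1,8-diene-3,7-diyl dibenzoate, via mono-adduct 5 (not isolated)
Conditions: [Ir(cod)Cl]2 (5 mol%), (S)-SEGPHOS (10 mol%), 4-cyano-3-nitrobenzoic acid (20 mol%), K3PO4 (20 mol%), THF, 90 °C, sealed tube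
Reagents that add atoms: none
Why: The ortho-cyclometalated iridium catalyst dehydrogenates a primary carbinol of 4 to the aldehyde and uses the hydride so gained to turn donor 3, after ionisation, into a nucleophilic (E)-σ-(benzoyloxy)allyl species of trivalent iridium, which adds to the transient aldehyde through a closed chair transition state; the cycle then repeats at the second carbinol of mono-adduct 5 (redox-neutral carbonyl allylation from the alcohol oxidation level, two-directional variant). The closest known reactions are the iridium-catalysed anti-(α-acyloxy)allylation of primary alcohols with allyl gem-dicarboxylates and the two-directional allylation and crotylation of propane-1,3-diol. No ring is closed. The anti relation C6/C7 and C9/C10 is set by the chair transition state with the (E)-configured acyloxyallyl group, the absolute sense at all four centres by the chiral bisphosphine, and the second addition should raise the enantiopurity of the C2-symmetric product because minor-sense events end up in separable diastereomers. The step needs oxidation of primary in preference to secondary carbinols, which the substrate secures because both new carbinols are secondary and the free aldehyde never accumulates, so elimination to acrolein is avoided.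

Step 3
Reactants: 6 (3S,4R,6R,7S)-4,6-dihydroxynona-1,8-diene-3,7-diyl dibenzoate
Product: 8 (3S,4S,6S,7S)-4,6-dichloronona-1,8-diene-3,7-diyl dibenzoate, via bis-triflate 7 (not isolated)
Conditions: Tf2O, pyridine, CH2Cl2, −30 °C; then n-Bu4NCl, toluene, 0 °C to rt
Reagents that add atoms: tetrabutylammonium chloride CCCC[N+](CCCC)(CCCC)CCCC.[Cl-]
Why: Triflation and SN2 displacement by chloride should invert C7 and C9, as in halide displacement of sugar triflates flanked by esters, the high chloride concentration at low temperature being meant to outrun benzoate participation; each anti diol monoester thus becomes a syn chlorohydrin ester.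

Step 4
Reactants: 8 (3S,4S,6S,7S)-4,6-dichloronona-1,8-diene-3,7-diyl dibenzoate
Product: 9 (3S,4S,6S,7S)-4,6-dichloronona-1,8-diene-3,7-diol
Conditions: i-Bu2AlH, CH2Cl2, −78 °C; aqueous potassium sodium tartrate work-up
Reagents that add atoms: none
Why: Reductive ester cleavage with a hydride reagent removes both benzoates without the free alkoxide/base conditions that would close the chlorohydrins to epoxides; no stereocentre is touched.

Step 5
Reactants: 10 (2R)-2-hydroxybutanoic acid
Product: 12 (2R)-2-[(tert-butyldimethylsilyl)oxy]butanoic acid, via silyl ester 11 (not isolated)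
Conditions: TBSCl, imidazole, DMF, rt; then K2CO3, MeOH/H2O, rt; aqueous citric acid work-up
Reagents that add atoms: tert-butyldimethylsilyl chloride CC(C)(C)[Si](C)(C)Cl
Why: Bis-silylation followed by selective solvolysis of the labile silyl ester should give the O-silyl acid; the future C13 stereocentre comes unchanged from the chiral pool.

Step 6
Reactants: 9 (3S,4S,6S,7S)-4,6-dichloronona-1,8-diene-3,7-diol (excess, recovered); 12 (2R)-2-[(tert-butyldimethylsilyl)oxy]butanoic acid
Product: 13 (3S,4S,6S,7S)-4,6-dichloro-7-hydroxynona-1,8-dien-3-yl (2R)-2-[(tert-butyldimethylsilyl)oxy]butanoate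
Conditions: EDC·HCl, DMAP (cat.), CH2Cl2, 0 °C
Reagents that add atoms: none
Why: Steglich esterification; the two hydroxyls of C2-symmetric 9 are homotopic, so mono-acylation gives one compound whichever end reacts, and the excess of diol limits bis-acylation.

Step 7
Reactants: 13 (3S,4S,6S,7S)-4,6-dichloro-7-hydroxynona-1,8-dien-3-yl (2R)-2-[(tert-butyldimethylsilyl)oxy]butanoate
Product: 14 (3S,4S,6S,7S)-7-({(3R)-3-[(tert-butyldimethylsilyl)oxy]pent-1-en-2-yl}oxy)-4,6-dichloronona-1,8-dien-3-ol
Conditions: Cp2TiMe2 (3 equiv), toluene, 70 °C, dark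
Reagents that add atoms: dimethyltitanocene (C5H5)2Ti(CH3)2 [CH3-].[CH3-].[Ti+4].[cH-]1cccc1.[cH-]1cccc1
Why: Petasis methylenation of the ester carbonyl through Cp2Ti=CH2 should give the 2-alkoxy-1-alkene; the neutral reagent spares the chlorohydrin and the surplus covers the free hydroxyl.

Step 8
Reactants: 14 (3S,4S,6S,7S)-7-({(3R)-3-[(tert-butyldimethylsilyl)oxy]pent-1-en-2-yl}oxy)-4,6-dichloronona-1,8-dien-3-ol
Product: 15 (4S,5S,7S,8S)-2-{(1R)-1-[(tert-butyldimethylsilyl)oxy]propyl}-5,7-dichloro-8-ethenyl-5,6,7,8-tetrahydro-4H-oxocin-4-ol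
Conditions: second-generation Grubbs catalyst RuCl2(H2IMes)(PCy3)(=CHPh) (15 mol%), 1,4-benzoquinone (10 mol%), toluene (2 mM), 70 °C
Reagents that add atoms: none
Why: Enol ether–olefin ring-closing metathesis should form the cis ring double bond C11=C12 and the eight-membered ring; only the vinyl group on the hydroxyl-bearing carbon can reach the enol ether, since the other would give a four-membered ring, so the two arms are told apart without a protecting group.

Step 9
Reactants: 15 (4S,5S,7S,8S)-2-{(1R)-1-[(tert-butyldimethylsilyl)oxy]propyl}-5,7-dichloro-8-ethenyl-5,6,7,8-tetrahydro-4H-oxocin-4-ol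
Product: 17 (4S,5S,7S,8S)-2-{(1R)-1-[(tert-butyldimethylsilyl)oxy]propyl}-5,7-dichloro-8-(2-hydroxyethyl)-5,6,7,8-tetrahydro-4H-oxocin-4-ol, via alkylborane 16 (not isolated)
Conditions: 9-BBN-H (3 equiv), THF, 0 °C to rt; then NaBO3·4H2O, THF/H2O, rt
Reagents that add atoms: sodium perborate [Na+].[O-]OB=O
Why: Hydroboration–oxidation: 9-BBN should add to the terminal vinyl group in the anti-Markovnikov sense much faster than to the hindered trisubstituted enol ether, and perborate oxidises the C–B bond under mild conditions.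

Step 10
Reactants: 17 (4S,5S,7S,8S)-2-{(1R)-1-[(tert-butyldimethylsilyl)oxy]propyl}-5,7-dichloro-8-(2-hydroxyethyl)-5,6,7,8-tetrahydro-4H-oxocin-4-ol
Product: 18 (2R,4S,5S,7S,8S)-2-{(1R)-1-[(tert-butyldimethylsilyl)oxy]propyl}-5,7-dichloro-8-(2-hydroxyethyl)oxocan-4-ol
Conditions: [Ir(cod)(PCy3)(py)]PF6 (10 mol%), H2 (1 atm), CH2Cl2, rt
Reagents that add atoms: none
Why: Hydroxyl-directed hydrogenation: the allylic C10 hydroxyl binds the cationic iridium centre and delivers H2 to its own face of C11=C12, a face that the hydroxyethyl arm at C6 shares, so H at C12 ends cis to O at C10, which is the (R) configuration and places the C12 and C6 side chains trans across the ring oxygen.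

Step 11
Reactants: 18 (2R,4S,5S,7S,8S)-2-{(1R)-1-[(tert-butyldimethylsilyl)oxy]propyl}-5,7-dichloro-8-(2-hydroxyethyl)oxocan-4-ol
Product: 19 2-[(2S,3S,5S,6S,8R)-8-{(1R)-1-[(tert-butyldimethylsilyl)oxy]propyl}-3,5-dichloro-6-hydroxyoxocan-2-yl]acetaldehyde
Conditions: TEMPO (10 mol%), PhI(OAc)2, CH2Cl2, rt
Reagents that add atoms: none
Why: Oxoammonium (TEMPO) oxidation is selective for the primary alcohol and should leave the secondary C10 carbinol untouched.

Step 12
Reactants: 19 2-[(2S,3S,5S,6S,8R)-8-{(1R)-1-[(tert-butyldimethylsilyl)oxy]propyl}-3,5-dichloro-6-hydroxyoxocan-2-yl]acetaldehyde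
Product: 20 (2R,4S,5S,7S,8S)-2-{(1R)-1-[(tert-butyldimethylsilyl)oxy]propyl}-5,7-dichloro-8-(2-oxoethyl)oxocan-4-yl acetate
Conditions: Ac2O, pyridine, DMAP (cat.), CH2Cl2, 0 °C
Reagents that add atoms: acetic anhydride CC(=O)OC(C)=O
Why: DMAP-catalysed acylation of the C10 hydroxyl installs the acetate of the target with retention; the mild base should avoid β-elimination of the β-alkoxy aldehyde.

Step 13
Reactants: 20 (2R,4S,5S,7S,8S)-2-{(1R)-1-[(tert-butyldimethylsilyl)oxy]propyl}-5,7-dichloro-8-(2-oxoethyl)oxocan-4-yl acetate; 21 1,3-bis(triisopropylsilyl)prop-1-yne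
Product: 23 (2R,4S,5S,7S,8S)-2-{(1R)-1-[(tert-butyldimethylsilyl)oxy]propyl}-5,7-dichloro-8-[(2Z)-5-(triisopropylsilyl)pent-2-en-4-yn-1-yl]oxocan-4-yl acetate, via β-silyl alkoxide 22 (not isolated)
Conditions: 21, n-BuLi, THF, −20 °C; then 20, −78 °C to rt
Reagents that add atoms: none
Why: Peterson olefination with the lithiated bis-silylpropyne: addition to the aldehyde and syn-elimination of silanolate should give the (Z)-enyne, the bulky triisopropylsilyl groups being the source of Z selectivity, and at −78 °C the aldehyde reacts far faster than the acetate.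

Step 14
Reactants: 23 (2R,4S,5S,7S,8S)-2-{(1R)-1-[(tert-butyldimethylsilyl)oxy]propyl}-5,7-dichloro-8-[(2Z)-5-(triisopropylsilyl)pent-2-en-4-yn-1-yl]oxocan-4-yl acetate
Product: 24 (2R,4S,5S,7S,8S)-5,7-dichloro-2-[(1R)-1-hydroxypropyl]-8-[(2Z)-pent-2-en-4-yn-1-yl]oxocan-4-yl acetate
Conditions: n-Bu4NF, AcOH (1:1), THF, 0 °C to rt
Reagents that add atoms: none
Why: Fluoride-mediated desilylation cleaves the alkynyl C–Si bond and the silyl ether in one operation, and the acetic acid buffer keeps the acetate and the chlorohydrin ester from base.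

Step 15
Reactants: 24 (2R,4S,5S,7S,8S)-5,7-dichloro-2-[(1R)-1-hydroxypropyl]-8-[(2Z)-pent-2-en-4-yn-1-yl]oxocan-4-yl acetate
Product: 25 (2R,4S,5S,7S,8S)-2-[(1S)-1-bromopropyl]-5,7-dichloro-8-[(2Z)-pent-2-en-4-yn-1-yl]oxocan-4-yl acetate
Conditions: CBr4, P(n-C8H17)3, toluene, 70 °C
Reagents that add atoms: carbon tetrabromide BrC(Br)(Br)Br
Why: Appel-type bromination: SN2 attack of bromide on the alkoxyphosphonium ion should invert C13, (R)-carbinol to (S)-bromide, which completes the target.

Compound list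
1 | acrolein (prop-2-enal) | C=CC=O | starting material
2 | benzoic anhydride | O=C(OC(=O)c1ccccc1)c1ccccc1 | starting material
3 | prop-2-ene-1,1-diyl dibenzoate | C=CC(OC(=O)c1ccccc1)OC(=O)c1ccccc1 | intermediate
4 | propane-1,3-diol | OCCCO | starting material
5 | (3S,4R)-4,6-dihydroxyhex-1-en-3-yl benzoate (mono-adduct) | C=C[C@H](OC(=O)c1ccccc1)[C@H](O)CCO | intermediate
6 | (3S,4R,6R,7S)-4,6-dihydroxynona-1,8-diene-3,7-diyl dibenzoate | C=C[C@H](OC(=O)c1ccccc1)[C@H](O)C[C@@H](O)[C@@H](OC(=O)c1ccccc1)C=C | intermediate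
7 | (3S,4R,6R,7S)-4,6-bis(trifluoromethanesulfonyloxy)nona-1,8-diene-3,7-diyl dibenzoate | C=C[C@H](OC(=O)c1ccccc1)[C@H](OS(=O)(=O)C(F)(F)F)C[C@@H](OS(=O)(=O)C(F)(F)F)[C@@H](OC(=O)c1ccccc1)C=C | intermediate
8 | (3S,4S,6S,7S)-4,6-dichloronona-1,8-diene-3,7-diyl dibenzoate | C=C[C@H](OC(=O)c1ccccc1)[C@@H](Cl)C[C@H](Cl)[C@@H](OC(=O)c1ccccc1)C=C | intermediate
9 | (3S,4S,6S,7S)-4,6-dichloronona-1,8-diene-3,7-diol | C=C[C@H](O)[C@@H](Cl)C[C@H](Cl)[C@@H](O)C=C | intermediate
10 | (2R)-2-hydroxybutanoic acid | CC[C@@H](O)C(=O)O | starting material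
11 | tert-butyldimethylsilyl (2R)-2-[(tert-butyldimethylsilyl)oxy]butanoate | CC[C@@H](O[Si](C)(C)C(C)(C)C)C(=O)O[Si](C)(C)C(C)(C)C | intermediate
12 | (2R)-2-[(tert-butyldimethylsilyl)oxy]butanoic acid | CC[C@@H](O[Si](C)(C)C(C)(C)C)C(=O)O | intermediate
13 | (3S,4S,6S,7S)-4,6-dichloro-7-hydroxynona-1,8-dien-3-yl (2R)-2-[(tert-butyldimethylsilyl)oxy]butanoate | C=C[C@H](OC(=O)[C@H](O[Si](C)(C)C(C)(C)C)CC)[C@@H](Cl)C[C@H](Cl)[C@@H](O)C=C | intermediate
14 | (3S,4S,6S,7S)-7-({(3R)-3-[(tert-butyldimethylsilyl)oxy]pent-1-en-2-yl}oxy)-4,6-dichloronona-1,8-dien-3-ol | C=C[C@H](OC(=C)[C@H](O[Si](C)(C)C(C)(C)C)CC)[C@@H](Cl)C[C@H](Cl)[C@@H](O)C=C | intermediate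
15 | (4S,5S,7S,8S)-2-{(1R)-1-[(tert-butyldimethylsilyl)oxy]propyl}-5,7-dichloro-8-ethenyl-5,6,7,8-tetrahydro-4H-oxocin-4-ol | C=C[C@H](O1)[C@@H](Cl)C[C@H](Cl)[C@@H](O)/C=C1/[C@H](O[Si](C)(C)C(C)(C)C)CC | intermediate
16 | B-alkyl-9-borabicyclo[3.3.1]nonane adduct of 15 at the terminal vinyl carbon, C10 hydroxyl as its 9-BBN borinate | C(C[C@H](O1)[C@@H](Cl)C[C@H](Cl)[C@@H](OB2C3CCCC2CCC3)/C=C1/[C@H](O[Si](C)(C)C(C)(C)C)CC)B1C2CCCC1CCC2 | intermediate
17 | (4S,5S,7S,8S)-2-{(1R)-1-[(tert-butyldimethylsilyl)oxy]propyl}-5,7-dichloro-8-(2-hydroxyethyl)-5,6,7,8-tetrahydro-4H-oxocin-4-ol | OCC[C@H](O1)[C@@H](Cl)C[C@H](Cl)[C@@H](O)/C=C1/[C@H](O[Si](C)(C)C(C)(C)C)CC | intermediate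
18 | (2R,4S,5S,7S,8S)-2-{(1R)-1-[(tert-butyldimethylsilyl)oxy]propyl}-5,7-dichloro-8-(2-hydroxyethyl)oxocan-4-ol | OCC[C@H](O1)[C@@H](Cl)C[C@H](Cl)[C@@H](O)C[C@@H]1[C@H](O[Si](C)(C)C(C)(C)C)CC | intermediate
19 | 2-[(2S,3S,5S,6S,8R)-8-{(1R)-1-[(tert-butyldimethylsilyl)oxy]propyl}-3,5-dichloro-6-hydroxyoxocan-2-yl]acetaldehyde | O=CC[C@H](O1)[C@@H](Cl)C[C@H](Cl)[C@@H](O)C[C@@H]1[C@H](O[Si](C)(C)C(C)(C)C)CC | intermediate
20 | (2R,4S,5S,7S,8S)-2-{(1R)-1-[(tert-butyldimethylsilyl)oxy]propyl}-5,7-dichloro-8-(2-oxoethyl)oxocan-4-yl acetate | O=CC[C@H](O1)[C@@H](Cl)C[C@H](Cl)[C@@H](OC(C)=O)C[C@@H]1[C@H](O[Si](C)(C)C(C)(C)C)CC | intermediate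
21 | 1,3-bis(triisopropylsilyl)prop-1-yne | CC(C)[Si](C(C)C)(C(C)C)CC#C[Si](C(C)C)(C(C)C)C(C)C | starting material
22 | lithium β-silyl alkoxide from addition of lithiated 21 to aldehyde 20 (two new centres undefined) | [Li+].[O-]C(C[C@H](O1)[C@@H](Cl)C[C@H](Cl)[C@@H](OC(C)=O)C[C@@H]1[C@H](O[Si](C)(C)C(C)(C)C)CC)C(C#C[Si](C(C)C)(C(C)C)C(C)C)[Si](C(C)C)(C(C)C)C(C)C | intermediate
23 | (2R,4S,5S,7S,8S)-2-{(1R)-1-[(tert-butyldimethylsilyl)oxy]propyl}-5,7-dichloro-8-[(2Z)-5-(triisopropylsilyl)pent-2-en-4-yn-1-yl]oxocan-4-yl acetate | CC(C)[Si](C(C)C)(C(C)C)C#C/C=C\C[C@H](O1)[C@@H](Cl)C[C@H](Cl)[C@@H](OC(C)=O)C[C@@H]1[C@H](O[Si](C)(C)C(C)(C)C)CC | intermediate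
24 | (2R,4S,5S,7S,8S)-5,7-dichloro-2-[(1R)-1-hydroxypropyl]-8-[(2Z)-pent-2-en-4-yn-1-yl]oxocan-4-yl acetate | C#C/C=C\C[C@H](O1)[C@@H](Cl)C[C@H](Cl)[C@@H](OC(C)=O)C[C@@H]1[C@H](O)CC | intermediate
25 | (2R,4S,5S,7S,8S)-2-[(1S)-1-bromopropyl]-5,7-dichloro-8-[(2Z)-pent-2-en-4-yn-1-yl]oxocan-4-yl acetate | C#C/C=C\C[C@@H]1O[C@@H]([C@@H](Br)CC)C[C@H](OC(C)=O)[C@@H](Cl)C[C@@H]1Cl | target

Total step count: 15. Longest linear sequence: 14 steps (steps 1–4 and 6–15, from acrolein); step 5 is a one-step side branch.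

Steps most likely to fail

1. Step 8 (enol ether–olefin ring-closing metathesis). The propagating carbene formed at the vinyl group next to the hydroxyl may fail to engage the hindered 1,1-disubstituted enol ether in an eight-membered closure, so that oligomerisation, isomerisation of the allylic alcohol or slow [3,3] rearrangement of the allyl vinyl ether takes over. The fallback sets out from 13 and closes the ring by intramolecular carbonyl alkylidenation of the ester instead of metathesis of a preformed enol ether. Silylation of the free hydroxyl of 13 with Et3SiOTf and 2,6-lutidine in CH2Cl2 at −78 °C would give the O-triethylsilyl diene ester F1. Olefinic-ester cyclisation of F1 under Takai–Utimoto conditions, TiCl4, Zn, catalytic PbCl2, TMEDA and CH3CHBr2 in THF at 65 °C, would then give the O-triethylsilyl oxocine F2, the triethylsilyl ether of 15; here the alkylidene that the reagent generates at the vinyl group next to the silyl ether olefinates the ester carbonyl intramolecularly, and the other vinyl group cannot close a ring of useful size. Buffered fluoride, n-Bu4NF and AcOH in THF at 0 °C, would remove the more labile triethylsilyl group of F2 and come back to the route at 15.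

2. Step 3 (double chloride displacement). The benzoates may participate, forming acyloxonium ions that lead to retention at C7 and C9 or deliver chloride to the allylic carbons C6 and C10; elimination of the triflates is a second risk. The fallback sets out from 6 and swaps the esters for non-participating ethers before the substitution. Acetonide formation on the 1,3-diol of 6 with 2,2-dimethoxypropane and PPTS in CH2Cl2 would give the acetonide dibenzoate F3. Reductive debenzoylation of F3 with i-Bu2AlH in CH2Cl2 at −78 °C would give the acetonide diol F4. Etherification of F4 with NaH, 4-methoxybenzyl chloride and n-Bu4NI in THF/DMF would give the acetonide bis-ether F5, in which both allylic carbinols carry 4-methoxybenzyl groups. Acetonide removal from F5 with PPTS in MeOH would give the diol bis-ether F6. Double Appel chlorination of F6 with inversion at both carbinols, using CCl4 and P(n-C8H17)3 in toluene at 70 °C, would give the dichloride bis-ether F7. Oxidative ether cleavage of F7 with DDQ in CH2Cl2 and pH 7 buffer would come back to the route at 9.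

3. Step 10 (hydroxyl-directed hydrogenation). Facial control may be poor in the flexible eight-membered ring, or traces of acid from the cationic iridium hydride may hydrolyse or isomerise the enol ether. The fallback sets out from 15 and replaces catalytic hydrogenation by an ionic reduction with internal hydride delivery. Treatment of 15 with Me4NBH(OAc)3 in AcOH/MeCN at −30 °C should protonate the enol ether at C11 to the C12 oxocarbenium ion, to which the acetoxyborohydride bound to the C10 hydroxyl delivers hydride on its own face, following the logic of the Evans–Saksena anti-reduction of β-hydroxy ketones. It would give the vinyl oxocane F8, which is 18 with an ethenyl group in place of the 2-hydroxyethyl group. Hydroboration–oxidation of F8 under the conditions of step 9 would come back to the route at 18.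

Further compounds
F1 | step 8 | (3S,4S,6S,7S)-4,6-dichloro-7-[(triethylsilyl)oxy]nona-1,8-dien-3-yl (2R)-2-[(tert-butyldimethylsilyl)oxy]butanoate | C=C[C@H](OC(=O)[C@H](O[Si](C)(C)C(C)(C)C)CC)[C@@H](Cl)C[C@H](Cl)[C@@H](O[Si](CC)(CC)CC)C=C
F2 | step 8 | (4S,5S,7S,8S)-2-{(1R)-1-[(tert-butyldimethylsilyl)oxy]propyl}-5,7-dichloro-8-ethenyl-4-[(triethylsilyl)oxy]-5,6,7,8-tetrahydro-4H-oxocine | C=C[C@H](O1)[C@@H](Cl)C[C@H](Cl)[C@@H](O[Si](CC)(CC)CC)/C=C1/[C@H](O[Si](C)(C)C(C)(C)C)CC
F3 | step 3 | acetonide of 6: (4R,6R)-2,2-dimethyl-1,3-dioxane-4,6-diyl bis[(1S)-prop-2-en-1-yl benzoate] | C=C[C@H](OC(=O)c1ccccc1)[C@H]2C[C@H]([C@@H](OC(=O)c3ccccc3)C=C)OC(C)(C)O2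
F4 | step 3 | (1S,1'S)-1,1'-[(4R,6R)-2,2-dimethyl-1,3-dioxane-4,6-diyl]bis(prop-2-en-1-ol) | C=C[C@H](O)[C@H]1C[C@H]([C@@H](O)C=C)OC(C)(C)O1
F5 | step 3 | bis(4-methoxybenzyl) ether of F4 | C=C[C@H](OCc1ccc(OC)cc1)[C@H]2C[C@H]([C@@H](OCc3ccc(OC)cc3)C=C)OC(C)(C)O2
F6 | step 3 | (3S,4R,6R,7S)-3,7-bis[(4-methoxybenzyl)oxy]nona-1,8-diene-4,6-diol | C=C[C@H](OCc1ccc(OC)cc1)[C@H](O)C[C@@H](O)[C@@H](OCc1ccc(OC)cc1)C=C
F7 | step 3 | (3S,4S,6S,7S)-4,6-dichloro-3,7-bis[(4-methoxybenzyl)oxy]nona-1,8-diene | C=C[C@H](OCc1ccc(OC)cc1)[C@@H](Cl)C[C@H](Cl)[C@@H](OCc1ccc(OC)cc1)C=C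
F8 | step 10 | (2R,4S,5S,7S,8S)-2-{(1R)-1-[(tert-butyldimethylsilyl)oxy]propyl}-5,7-dichloro-8-ethenyloxocan-4-ol | C=C[C@H](O1)[C@@H](Cl)C[C@H](Cl)[C@@H](O)C[C@@H]1[C@H](O[Si](C)(C)C(C)(C)C)CC
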